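**Retrosynthetic overview**

1. The strategy rests on three adjacent carbons: C6 carries the lactone oxygen (ring C: O6, C6, C7, C11, C12), C7 the C7–C11 bond, C8 the crotonate oxygen, with the lactone trans-fused and O8 anti to C11. This is the pattern left when a carbanion hung from O6 as its diethylphosphonoacetate opens a 7,8-cis-epoxide at C7 with inversion; the α-phosphono lactone so formed then gives C11=C13 with formaldehyde in the same flask.
2. Ring A (furanone: O, C3, C2, C1, C10) holds C10–O–C3–C4 antiperiplanar, so by a geometric estimate the oxa-bridged nine-membered ring B (O, C3 to C10) closes only over an extended C6–C7–C8–C9. A cis-epoxide (C6 and C9 syn) should not fit into ring B, so the opening is run on the diene in which ring B is still open between C4 and C5, and ring B is closed afterwards.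
3. Disconnections, backwards: O15–PMB and O8–crotonyl; C4=C5 (ring-closing metathesis); C7–C11 and C11=C13 (key step); O6–C12 with inversion at C6 (Mitsunobu); 7,8-epoxide (peracid, A(1,3) control); C7=C8 (semihydrogenation) and C6–C7 (alkynylation of acrolein); ring A (aldol, oxidation, cyclodehydration); C9–C10 (alkylation of the lactic acid dioxolanone).
4. Order of ring formation: A (step 9), C (step 15), B (step 16).

Key step: step 15

Remark: carbons are numbered C1 (ketone), C2=C3, C4 (bearing C15)=C5, C6 to C10 (C14 on C10), C11(=C13)–C12 (lactone carbonyl); "seco" means ring B open between C4 and C5, each carrying =CH2. Formaldehyde 21 is used as paraformaldehyde. The sense of induction of the ProPhenol ligand in step 11 is not asserted: the antipode that gives the 6R carbinol is used.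

**Route**

Step 1
Reactants: 1 (S)-lactic acid; 2 pivalaldehyde
Product: 3 (2S,5S)-2-tert-butyl-5-methyl-1,3-dioxolan-4-one (cis)
Conditions: p-TsOH (cat.), H2SO4 (cat.), pentane, reflux, water separator; cis isomer crystallised
Reagents that add atoms: none
Why: Acid-catalysed acetalisation (first stage of self-regeneration of stereocentres) should give mainly the cis dioxolanone, the lactate centre being carried over unchanged and the acetal centre set cis to the methyl group under thermodynamic control.

Step 2
Reactants: 3 (2S,5S)-2-tert-butyl-5-methyl-1,3-dioxolan-4-one; 4 3-bromo-1-(trimethylsilyl)prop-1-yne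
Product: 5 (2S,5R)-2-tert-butyl-5-methyl-5-[3-(trimethylsilyl)prop-2-yn-1-yl]-1,3-dioxolan-4-one
Conditions: LiN(iPr)2, THF, −78 °C; then 4, −78 → −30 °C
Reagents that add atoms: none
Why: Enolate alkylation in which the propargylic bromide enters anti to the tert-butyl group, so that C10 is set (R) with net retention of the lactate configuration and C7–C9 are attached.

Step 3
Reactants: 5 (2S,5R)-alkylated dioxolanone
Product: 6 (2R)-2-hydroxy-N-methoxy-N,2-dimethyl-5-(trimethylsilyl)pent-4-ynamide
Conditions: MeNH(OMe)·HCl, iPrMgCl, THF, −20 → 0 °C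
Reagents that add atoms: N,O-dimethylhydroxylamine hydrochloride, CNOC.Cl
Why: Aminolysis of the activated acylal ester to the Weinreb amide, the hemiacetal alkoxide leaving group collapsing with loss of pivalaldehyde to free the tertiary hydroxyl.

Step 4
Reactants: 6 Weinreb amide
Product: 7 (3R)-3-hydroxy-3-methyl-6-(trimethylsilyl)hex-5-yn-2-one
Conditions: MeMgBr (3.5 equiv), THF, 0 °C
Reagents that add atoms: methylmagnesium bromide, C[Mg]Br
Why: Weinreb ketone synthesis, the chelated tetrahedral intermediate stopping at the methyl ketone (the methyl group becomes C2).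

Step 5
Reactants: 8 2-methylidenepropane-1,3-diol
Product: 9 2-{[(4-methoxybenzyl)oxy]methyl}prop-2-en-1-ol
Conditions: NaH (1 equiv), 4-methoxybenzyl chloride (1 equiv), Bu4NI (cat.), THF/DMF, 0 °C → rt
Reagents that add atoms: 4-methoxybenzyl chloride, COc1ccc(CCl)cc1
Why: Williamson etherification of a symmetric diol with one equivalent of base and halide gives the mono ether (C15–O protected).

Step 6
Reactants: 9 mono-PMB ether
Product: 10 2-{[(4-methoxybenzyl)oxy]methyl}prop-2-enal
Conditions: MnO2, CH2Cl2, rt
Reagents that add atoms: none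
Why: Selective oxidation of the allylic alcohol by MnO2 gives the enal that supplies C3, C4 and C15.

Step 7
Reactants: 7 (3R)-ketol; 10 enal
Product: 11 (6R)-3,6-dihydroxy-2-{[(4-methoxybenzyl)oxy]methyl}-6-methyl-9-(trimethylsilyl)non-1-en-8-yn-5-one (both C3 epimers)
Conditions: LiN(iPr)2 (2.2 equiv), THF, −78 °C; then 10
Reagents that add atoms: none
Why: Aldol addition of the kinetic methyl-ketone enolate (alkoxide–enolate dianion) to the aldehyde carbon forms C2–C3, the new carbinol centre being removed in step 8.

Step 8
Reactants: 11 aldol adduct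
Product: 12 (6R)-6-hydroxy-2-{[(4-methoxybenzyl)oxy]methyl}-6-methyl-9-(trimethylsilyl)non-1-en-8-yne-3,5-dione
Conditions: Dess–Martin periodinane, NaHCO3, CH2Cl2, 0 °C → rt
Reagents that add atoms: none
Why: Dess–Martin oxidation of the secondary allylic alcohol (the tertiary hydroxyl is inert) gives the α′-hydroxy 1,3-diketone.

Step 9
Reactants: 12 hydroxy diketone
Product: 13 (2R)-5-{3-[(4-methoxybenzyl)oxy]prop-1-en-2-yl}-2-methyl-2-[3-(trimethylsilyl)prop-2-yn-1-yl]furan-3(2H)-one
Conditions: 1 M aq. HCl, THF, rt
Reagents that add atoms: none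
Why: Acid-catalysed cyclodehydration (hemiketalisation of the C10 hydroxyl onto the C3 carbonyl, then loss of water) closes the 3(2H)-furanone, ring A.

Step 10
Reactants: 13 silylalkyne furanone
Product: 14 (2R)-5-{3-[(4-methoxybenzyl)oxy]prop-1-en-2-yl}-2-methyl-2-(prop-2-yn-1-yl)furan-3(2H)-one
Conditions: Bu4NF, AcOH, THF, 0 °C
Reagents that add atoms: none
Why: Fluoride-induced protodesilylation of the alkynylsilane, buffered with acetic acid so that no nucleophile adds to the dienone.

Step 11
Reactants: 14 terminal alkyne; 15 acrolein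
Product: 16 (6R,10R)-enynol: (2R)-2-[(4R)-4-hydroxyhex-5-en-2-yn-1-yl]-5-{3-[(4-methoxybenzyl)oxy]prop-1-en-2-yl}-2-methylfuran-3(2H)-one
Conditions: Me2Zn, ProPhenol (antipode giving 6R, 20 mol %), Ph3PO, toluene, 0–4 °C; then 15
Reagents that add atoms: none
Why: Zinc–ProPhenol catalysed asymmetric alkynylation of an enal (1,2-addition of the alkynylzinc) forms C6–C7 and sets C6 (R) by reagent control, the non-enolisable furanone ketone and the dienone being left alone by the organozinc.

Step 12
Reactants: 16 enynol
Product: 17 (6R,7Z,10R)-dienol: (2R)-2-[(2Z,4R)-4-hydroxyhexa-2,5-dien-1-yl]-5-{3-[(4-methoxybenzyl)oxy]prop-1-en-2-yl}-2-methylfuran-3(2H)-one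
Conditions: H2 (1 atm), Pd/CaCO3 poisoned with Pb(OAc)2 (Lindlar catalyst), quinoline, EtOAc, rt, stopped at one equivalent
Reagents that add atoms: none
Why: Lindlar semihydrogenation adds H2 syn to the alkyne and should give the Z C7=C8 alkene, the alkyne being reduced faster than the vinyl and conjugated alkenes.

Step 13
Reactants: 17 Z-dienol
Product: 18 threo epoxy alcohol (6R,7S,8R,10R): 7,8-cis-epoxide on the face of the C6 hydroxyl in the conformer with H6 in the alkene plane
Conditions: mCPBA, NaHCO3, CH2Cl2, 0 °C
Reagents that add atoms: 3-chloroperoxybenzoic acid, O=C(OO)c1cccc(Cl)c1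
Why: Hydroxyl-directed peracid epoxidation of a Z-allylic alcohol, in which A(1,3) strain holds H6 in the alkene plane and the hydrogen-bonded peracid delivers oxygen to the hydroxyl face, should set C7 and C8 as the threo isomer, while the dienone alkenes (electron-poor) and the vinyl group react more slowly.

Step 14
Reactants: 18 threo epoxy alcohol; 19 diethylphosphonoacetic acid
Product: 20 erythro seco epoxide C6 diethylphosphonoacetate (6S,7R,8R,10R): the key-step precursor with ring B open between C4 and C5
Conditions: PPh3, DIAD, THF, 0 °C → rt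
Reagents that add atoms: none
Why: Mitsunobu esterification (SN2 displacement of the alkoxyphosphonium by the carboxylate) inverts C6 and so brings O6 anti to the epoxide oxygen, the arrangement from which a group hung on O6 can reach the back side of C7.

Step 15
Reactants: 20 erythro seco epoxide phosphonoacetate; 21 formaldehyde
Product: 23 seco 8-hydroxy α-methylene lactone (6S,7S,8R,10R), via α-phosphono lactone 22 (not isolated)
Conditions: LiN(SiMe3)2 (1.0 equiv), THF (0.005 M), −78 → 50 °C; then (CH2O)n, 0 °C → rt
Reagents that add atoms: none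
Why: Proposed new method: the base deprotonates the phosphonoacetate; because the phosphoryl group can carry the charge outside the forming ring, the ester carbonyl is free to twist and carbanion C11 can attack C7 from the face opposite the epoxide oxygen in a 5-exo-tet closure that forms ring C and releases the C8 alkoxide, which is protonated by the more acidic α-phosphono lactone 22, whose anion then olefinates formaldehyde (Horner–Wadsworth–Emmons) to give C11=C13. The closest known reactions are the intermolecular opening of epoxides by phosphonoacetate anions followed by methylenation of the α-phosphono lactone with formaldehyde, and the closure of O-tethered phosphonoacetates onto the carbon β to the ester oxygen in butenolide synthesis by intramolecular Horner–Wadsworth–Emmons reaction; the tethered opening of an epoxide is untested. C7 is the only lasting new stereocentre and is set by SN2 inversion of the epoxide carbon, C6 and C8 keeping their oxygens untouched, while C11 is epimeric in 22 and becomes sp2. The step needs attack at C7 and not C8, C- and not O-alkylation, and no addition to the dienone: the five-membered transition state from O6 should favour C7, O-alkylation to a ketene acetal should be reversible whereas C–C bond formation is not, and high dilution with one equivalent of base should suppress intermolecular Michael addition. Proton transfer from 22 to the C8 alkoxide removes the nucleophile that could move the lactone to O8 or attack phosphorus.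

Step 16
Reactants: 23 seco 8-hydroxy α-methylene lactone
Product: 24 furanone-bridged 8-hydroxy α-methylene lactone, C15 4-methoxybenzyl ether (6S,7S,8R,10R; C4=C5 Z)
Conditions: second-generation Hoveyda–Grubbs catalyst (10 mol %), 1,4-benzoquinone (cat.), toluene (0.002 M), 80 °C
Reagents that add atoms: none
Why: Ring-closing olefin metathesis between the C5 vinyl and C4 methylidene groups closes ring B, in which only the Z alkene (C3 and C6 cis) is possible; C6–C9 are now sp3 and can take the extended shape the furanone bridge demands, and the α-methylene lactone is too electron-poor and hindered to compete.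

Step 17
Reactants: 24 bridged 8-hydroxy lactone
Product: 25 8-O-crotonate, C15 4-methoxybenzyl ether
Conditions: (E)-crotonic anhydride, Et3N, DMAP (cat.), CH2Cl2, 0 °C
Reagents that add atoms: (2E)-but-2-enoic anhydride, C/C=C/C(=O)OC(=O)/C=C/C
Why: DMAP-catalysed acylation of the only free hydroxyl (C8) with retention, placed after the metathesis so that the crotonate alkene cannot take part in it.

Step 18
Reactants: 25 crotonate PMB ether
Product: 26 CNP0225232.1
Conditions: DDQ, CH2Cl2/pH 7 buffer, 0 °C
Reagents that add atoms: none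
Why: Oxidative cleavage of the 4-methoxybenzyl ether by DDQ (hydride abstraction, hydrolysis of the oxocarbenium ion) frees the C15 alcohol without touching the dienone, the crotonate or the methylene lactone.

**Compound list**

1 | (S)-lactic acid | C[C@H](O)C(=O)O | starting material
2 | pivalaldehyde | CC(C)(C)C=O | starting material
3 | (2S,5S)-2-tert-butyl-5-methyl-1,3-dioxolan-4-one | C[C@@H]1O[C@H](C(C)(C)C)OC1=O | intermediate
4 | 3-bromo-1-(trimethylsilyl)prop-1-yne | C[Si](C)(C)C#CCBr | starting material
5 | (2S,5R)-2-tert-butyl-5-methyl-5-[3-(trimethylsilyl)prop-2-yn-1-yl]-1,3-dioxolan-4-one | C[C@]1(CC#C[Si](C)(C)C)O[C@H](C(C)(C)C)OC1=O | intermediate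
6 | (2R)-2-hydroxy-N-methoxy-N,2-dimethyl-5-(trimethylsilyl)pent-4-ynamide | CON(C)C(=O)[C@](C)(O)CC#C[Si](C)(C)C | intermediate
7 | (3R)-3-hydroxy-3-methyl-6-(trimethylsilyl)hex-5-yn-2-one | CC(=O)[C@](C)(O)CC#C[Si](C)(C)C | intermediate
8 | 2-methylidenepropane-1,3-diol | C=C(CO)CO | starting material
9 | 2-{[(4-methoxybenzyl)oxy]methyl}prop-2-en-1-ol | C=C(CO)COCc1ccc(OC)cc1 | intermediate
10 | 2-{[(4-methoxybenzyl)oxy]methyl}prop-2-enal | C=C(C=O)COCc1ccc(OC)cc1 | intermediate
11 | aldol adduct, (6R)-3,6-dihydroxy-2-{[(4-methoxybenzyl)oxy]methyl}-6-methyl-9-(trimethylsilyl)non-1-en-8-yn-5-one, C3 epimers | C=C(COCc1ccc(OC)cc1)C(O)CC(=O)[C@](C)(O)CC#C[Si](C)(C)C | intermediate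
12 | (6R)-6-hydroxy-2-{[(4-methoxybenzyl)oxy]methyl}-6-methyl-9-(trimethylsilyl)non-1-en-8-yne-3,5-dione | C=C(COCc1ccc(OC)cc1)C(=O)CC(=O)[C@](C)(O)CC#C[Si](C)(C)C | intermediate
13 | (2R)-5-{3-[(4-methoxybenzyl)oxy]prop-1-en-2-yl}-2-methyl-2-[3-(trimethylsilyl)prop-2-yn-1-yl]furan-3(2H)-one | C[Si](C)(C)C#CC[C@@]1(C)OC(C(=C)COCc2ccc(OC)cc2)=CC1=O | intermediate
14 | (2R)-5-{3-[(4-methoxybenzyl)oxy]prop-1-en-2-yl}-2-methyl-2-(prop-2-yn-1-yl)furan-3(2H)-one | C#CC[C@@]1(C)OC(C(=C)COCc2ccc(OC)cc2)=CC1=O | intermediate
15 | acrolein | C=CC=O | starting material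
16 | (6R,10R)-enynol, (2R)-2-[(4R)-4-hydroxyhex-5-en-2-yn-1-yl]furanone | O[C@H](C=C)C#CC[C@@]1(C)OC(C(=C)COCc2ccc(OC)cc2)=CC1=O | intermediate
17 | (6R,7Z,10R)-dienol, (2R)-2-[(2Z,4R)-4-hydroxyhexa-2,5-dien-1-yl]furanone | O[C@H](C=C)/C=C\C[C@@]1(C)OC(C(=C)COCc2ccc(OC)cc2)=CC1=O | intermediate
18 | threo epoxy alcohol (6R,7S,8R,10R), 7,8-cis-epoxide | O[C@H](C=C)[C@@H]1O[C@@H]1C[C@@]2(C)OC(C(=C)COCc3ccc(OC)cc3)=CC2=O | intermediate
19 | diethylphosphonoacetic acid | CCOP(=O)(CC(=O)O)OCC | starting material
20 | erythro seco 7,8-cis-epoxide C6 diethylphosphonoacetate (6S,7R,8R,10R), key-step precursor | CCOP(=O)(OCC)CC(=O)O[C@@H](C=C)[C@@H]1O[C@@H]1C[C@@]2(C)OC(C(=C)COCc3ccc(OC)cc3)=CC2=O | intermediate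
21 | formaldehyde | C=O | starting material
22 | seco 8-hydroxy α-(diethoxyphosphoryl) lactone, C11 epimers, other centres as in 23 | CCOP(=O)(OCC)C1C(=O)O[C@@H](C=C)[C@@H]1[C@H](O)C[C@@]2(C)OC(C(=C)COCc3ccc(OC)cc3)=CC2=O | intermediate (not isolated)
23 | seco 8-hydroxy α-methylene lactone (6S,7S,8R,10R), key-step product | C=C1C(=O)O[C@@H](C=C)[C@@H]1[C@H](O)C[C@@]2(C)OC(C(=C)COCc3ccc(OC)cc3)=CC2=O | intermediate
24 | furanone-bridged 8-hydroxy α-methylene lactone, C15 4-methoxybenzyl ether | C=C1C(=O)O[C@H]2/C=C(/COCc3ccc(OC)cc3)C3=CC(=O)[C@@](C)(C[C@@H](O)[C@H]12)O3 | intermediate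
25 | 8-O-[(E)-but-2-enoyl] derivative of 24 | C=C1C(=O)O[C@H]2/C=C(/COCc3ccc(OC)cc3)C3=CC(=O)[C@@](C)(C[C@@H](OC(=O)/C=C/C)[C@H]12)O3 | intermediate
26 | CNP0225232.1 | C=C1C(=O)O[C@H]2/C=C(/CO)C3=CC(=O)[C@@](C)(C[C@@H](OC(=O)/C=C/C)[C@H]12)O3 | target

**Step count**

Total: 18 steps. Longest linear sequence: 16 steps from (S)-lactic acid (steps 1–4 and 7–18); steps 5 and 6 make the enal 10.

**Steps most likely to fail**

Step 15 (key step). The enolate oxygen may alkylate in place of carbon, or the carbanion may attack C8 or add to the dienone of another molecule, or the epoxide may prove too poor an electrophile for the phosphonate carbanion. The fallback builds the lactone and the methylene group in separate, known operations with a malonate, the doubly stabilised carbanion class established for intramolecular alkylation by epoxides. It sets out from epoxy alcohol 18. Mitsunobu esterification with 2-(trimethylsilyl)ethyl hydrogen malonate gives the inverted mixed malonate F1. NaH in THF closes the lactone at C7 to the α-[2-(trimethylsilyl)ethoxycarbonyl] lactone F2, and Bu4NF frees the α-carboxy lactone F3. Decarboxylative Mannich methylenation (Et2NH, aqueous formaldehyde; then NaOAc, AcOH, heat) comes back to the route at 23.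

Step 16. The carbene loaded on the C5 vinyl group may be held as a chelate by the lactone carbonyl, or may react between molecules faster than it closes the strained bridged ring onto the hindered, electron-poor C4 methylidene group, so that oligomers form. The fallback closes the carbocycle before the oxygen bridge exists. It sets out from aldol adduct 11. The secondary C3 hydroxyl is silylated (tBuMe2SiCl, imidazole) to silyl ether F4, and K2CO3 in methanol frees the terminal alkyne F5. The operations of steps 11 to 15 are then run on this open series: alkynylation of acrolein gives enynol F6, semihydrogenation gives Z-dienol F7, and hydroxyl-directed epoxidation (VO(acac)2, tBuOOH, which spares the now unconjugated methylidene group) gives threo epoxy alcohol F8. Mitsunobu esterification with 19 gives phosphonoacetate F9, and base followed by formaldehyde gives α-methylene lactone F10. Ring-closing metathesis of F10 closes an unbridged ten-membered carbocycle, silyl ether F11, with the Z C4=C5 bond expected as the more stable geometry in this ring size. HF·pyridine gives triol F12, MnO2 oxidises only the allylic C3 hydroxyl to the 1,3-diketone F13, and dilute acid closes the furanone across the ring, which comes back to the route at 24.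

Step 14. The displacement may take the SN2′ course at the vinyl terminus, the activated allylic carbinol may eliminate, or the acidic methylene of the phosphonoacetic acid may be alkylated. The fallback inverts C6 by oxidation and reduction instead of substitution. It sets out from 18. Dess–Martin oxidation gives epoxy enone F14. Reduction with Zn(BH4)2 in ether at −30 °C, under chelation between the ketone and epoxide oxygens, is expected to give the erythro epoxy alcohol F15. Esterification of F15 with 19 (DCC, DMAP, CH2Cl2), which retains C6, comes back to the route at 20.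

**Further compounds**

F1 | step 15 | erythro seco epoxide C6 2-(trimethylsilyl)ethyl malonate (6S,7R,8R,10R) | C[Si](C)(C)CCOC(=O)CC(=O)O[C@@H](C=C)[C@@H]1O[C@@H]1C[C@@]2(C)OC(C(=C)COCc3ccc(OC)cc3)=CC2=O
F2 | step 15 | seco 8-hydroxy lactone with 2-(trimethylsilyl)ethoxycarbonyl on C11 | C[Si](C)(C)CCOC(=O)C1C(=O)O[C@@H](C=C)[C@@H]1[C@H](O)C[C@@]2(C)OC(C(=C)COCc3ccc(OC)cc3)=CC2=O
F3 | step 15 | seco 8-hydroxy lactone C11 carboxylic acid | OC(=O)C1C(=O)O[C@@H](C=C)[C@@H]1[C@H](O)C[C@@]2(C)OC(C(=C)COCc3ccc(OC)cc3)=CC2=O
F4 | step 16 | C3 tert-butyldimethylsilyl ether of 11 | C=C(COCc1ccc(OC)cc1)C(O[Si](C)(C)C(C)(C)C)CC(=O)[C@](C)(O)CC#C[Si](C)(C)C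
F5 | step 16 | terminal alkyne from F4 | C=C(COCc1ccc(OC)cc1)C(O[Si](C)(C)C(C)(C)C)CC(=O)[C@](C)(O)CC#C
F6 | step 16 | open-chain (6R)-enynol | C=C(COCc1ccc(OC)cc1)C(O[Si](C)(C)C(C)(C)C)CC(=O)[C@](C)(O)CC#C[C@H](O)C=C
F7 | step 16 | open-chain (6R,7Z)-dienol | C=C(COCc1ccc(OC)cc1)C(O[Si](C)(C)C(C)(C)C)CC(=O)[C@](C)(O)C/C=C\[C@H](O)C=C
F8 | step 16 | open-chain threo epoxy alcohol | C=C(COCc1ccc(OC)cc1)C(O[Si](C)(C)C(C)(C)C)CC(=O)[C@](C)(O)C[C@H]1O[C@H]1[C@H](O)C=C
F9 | step 16 | open-chain erythro epoxide C6 diethylphosphonoacetate | C=C(COCc1ccc(OC)cc1)C(O[Si](C)(C)C(C)(C)C)CC(=O)[C@](C)(O)C[C@H]1O[C@H]1[C@@H](OC(=O)CP(=O)(OCC)OCC)C=C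
F10 | step 16 | open-chain 8-hydroxy α-methylene lactone, furanone not yet closed | C=C1C(=O)O[C@@H](C=C)[C@@H]1[C@H](O)C[C@@](C)(O)C(=O)CC(O[Si](C)(C)C(C)(C)C)C(=C)COCc2ccc(OC)cc2
F11 | step 16 | ten-membered carbocycle, Z C4=C5, C3 silyl ether | C=C1C(=O)O[C@H]2/C=C(/COCc3ccc(OC)cc3)C(O[Si](C)(C)C(C)(C)C)CC(=O)[C@@](C)(C[C@@H](O)[C@H]12)O
F12 | step 16 | ten-membered 3,8,10-triol | C=C1C(=O)O[C@H]2/C=C(/COCc3ccc(OC)cc3)C(O)CC(=O)[C@@](C)(C[C@@H](O)[C@H]12)O
F13 | step 16 | ten-membered 1,3-diketone | C=C1C(=O)O[C@H]2/C=C(/COCc3ccc(OC)cc3)C(=O)CC(=O)[C@@](C)(C[C@@H](O)[C@H]12)O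
F14 | step 14 | epoxy enone, C6 ketone of 18 | C=CC(=O)[C@@H]1O[C@@H]1C[C@@]2(C)OC(C(=C)COCc3ccc(OC)cc3)=CC2=O
F15 | step 14 | erythro epoxy alcohol (6S), C6 epimer of 18 | O[C@@H](C=C)[C@@H]1O[C@@H]1C[C@@]2(C)OC(C(=C)COCc3ccc(OC)cc3)=CC2=O
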